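4 questions stand on two flasks, maple and birch, and the reckoning below follows how fast the share that is not yet ring reaches ring.

| flask | substrate | temperature | remark | time |
|---|---|---|---|---|
| Monday's | 0.25 mM | 95 °C | run made earlier |  |
| Wednesday's | 1 mM | 114 °C | run made earlier |  |
| maple | 0.50 mM | 110 °C |  | 12 min |
| birch | 0.50 mM | 118 °C |  | 12 min |

| run | time / min | ring / % | substrate / % |
|---|---|---|---|
| Monday's | 2.00 | 33.3 | 29.2 |
| Monday's | 5.00 | 51.0 | 10.2 |
| Monday's | 10.0 | 63.2 | 5.8 |
| Monday's | 15.0 | 71.2 | 6.1 |
| Wednesday's | 0.833 | 47.4 | 14.1 |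
| Wednesday's | 2.50 | 68.0 | 5.4 |
| Wednesday's | 5.00 | 79.0 | 2.5 |
| Wednesday's | 8.00 | 87.6 | 2.7 |

(standard deviation of a reading: 1 percentage point)

- a species is counted by the substrate in it: one open dimer counts as two
- steps under discussion: substrate -> ring; 2 substrate <-> open dimer; substrate <-> dormant form

* which of the two there is more of at the end, counted by the substrate in each, maple (ring / open dimer)
* which of the two there is more of at the end, counted by the substrate in each, birch (ring / open dimer)
* final ring, as a percentage of the substrate charged, in maple
* final ring, as a percentage of the substrate charged, in birch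

Take first the main step by itself. Monday's first reading puts the fall of substrate at 0.616 min⁻¹, a half-life of 1.13 min, shorter than the 12 min asked. If all of that fall went to ring, ring at Monday's 95 °C would reach 99.9 % in 12 min.

The readings refuse this picture. Ring and substrate leave 38.8 % unaccounted at 5.00 min on Monday and 38.5 % at 0.833 min on Wednesday. That balance is a reservoir of open dimer and dormant form, a resting state that these readings cannot divide. Monday's substrate stands at 5.8 % and then 6.1 %, yet ring climbs from 63.2 % to 71.2 %.

The quantity to carry is therefore the drain rate: the first-order constant at which the share that isn't ring falls once substrate is down to a few percent. The last two readings give 0.0490 min⁻¹ on Monday and 0.176 min⁻¹ on Wednesday, both carrying the scatter. The two runs differ in charge as well as in temperature, so the apparent activation energy read from them, 79.6 kJ mol⁻¹, holds both changes together. Taken as it stands, it gives maple's drain rate, 0.136 min⁻¹, and birch's, 0.226 min⁻¹.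

Run back to zero time, the drain lines start from 60.1 % on Monday, at c(substrate) 0.25 mM, and 50.5 % on Wednesday, at 1 mM. For maple and birch, at 0.50 mM, this reckoning takes their mean, 55.3 %. This reckoning gives ring 89.1 % in maple and 96.3 % in birch.

The forecast says ring 88 % (82 % to 93 %) in maple and 95 % (90 % to 98 %) in birch, lower than this reckoning: “Ring dominates in both”.

Maple ends at 92.1 % ring and birch at 98.1 %, with open dimer at 4.68 % and 1.45 %. Starting from maple's 19.4 % unringed at 6.00 min, the drain rate gives 8.58 % at 12.0 min, and the flask holds 7.90 %. Starting from birch's 6.92 %, it gives 1.78 %, and the flask holds 1.90 %. Birch's ring moves by 6 points when read at 5.50 min with the amounts held, or when charged with 3.32 mM with the time held.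

    substrate → ring (k = 0.0190 s⁻¹, Ea = 102 kJ mol⁻¹)
    2 substrate ⇌ open dimer (K = 6000 M⁻¹, k = 9.70 M⁻¹ s⁻¹, Ea = 39.0 kJ mol⁻¹, ΔH = −45.0 kJ mol⁻¹)
    substrate ⇌ dormant form (K = 1.60, k = 0.0140 s⁻¹, Ea = 92.0 kJ mol⁻¹, ΔH = −8.00 kJ mol⁻¹)
    (constants at 110 °C)

The runs were computed with constants of no real substance; scatter was added.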